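Readings and results were generated by integration for substances that don't exist, and the scatter is random.

In a one-step world each reagent makes one target, so 1.40 mM of reagent on 2.0 mM of starting material would cap target at 70.0%. The earlier runs show how far a real flask stays under such a cap.

| flask | starting material | reagent | second substrate | third substrate | temperature | remark | time |
|---|---|---|---|---|---|---|---|
| spring | 2 mM | 2 mM | 2 mM | 4 mM | 62 °C | run made earlier |  |
| midnight | 2 mM | 3.1 mM | 2 mM | 4 mM | 90 °C | run made earlier |  |
| summer | 1 mM | 1.4 mM | 2 mM | 4 mM | 62 °C | run made earlier |  |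
| zeta | 2.0 mM | 1.40 mM | 2.00 mM | 4.00 mM | 100 °C |  | 15 min |
| theta | 2.0 mM | 1.40 mM | 2.00 mM | 4.00 mM | 75 °C |  | 15 min |
| gamma | 2.0 mM | 1.40 mM | 2.00 mM | 4.00 mM | 50 °C |  | 15 min |

| run | time / min | target / % | starting material / % |
|---|---|---|---|
| spring | 10.0 | 56 | 30 |
| spring | 20.0 | 59 | 22 |
| spring | 30.0 | 58 | 22 |
| spring | 40.0 | 56 | 24 |
| spring | 50.0 | 58 | 21 |
| spring | 60.0 | 56 | 16 |
| midnight | 1.00 | 81 | 16 |
| midnight | 3.00 | 81 | 12 |
| midnight | 5.00 | 83 | 10 |
| midnight | 8.00 | 81 | 2 |
| midnight | 10.0 | 80 | 6 |
| midnight | 15.0 | 85 | 2 |
| summer | 12.0 | 53 | 32 |
| summer | 25.0 | 57 | 25 |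
| summer | 30.0 | 58 | 28 |
| summer | 50.0 | 61 | 19 |
| summer | 60.0 | 52 | 18 |

(scatter of a reading: 2 percentage points)



1. which flask leads in amount of target, in percent of the starting material charged ("all alike" within 1.5 percentage points) (zeta / theta / gamma / all alike)
2. how much target is there at the end, in percent of the starting material charged: zeta
3. how much target is there at the end, in percent of the starting material charged: theta
4. how much target is there at the end, in percent of the starting material charged: gamma

The next plate has to settle whether its wells go to temperature or to reagent charge, and counting turnovers serves that choice. The spring plateau averages 57.2%, which gives 0.572 as the reagent yield f, target formed per reagent charged. Summer, at the same temperature with less starting material and less reagent against unchanged second and third substrate, reads 0.401, lower than spring, so those substrates look like rivals for the reagent. Midnight, at 90 °C and with more reagent, reads 0.528, but its starting material reads 2% at 15.0 min, so that figure may understate f and shows no clear temperature trend.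

The new flasks charge starting material and both rivals as spring does, so the reckoning here carries the spring f: target is f times 70.0%, or 40.0% in each of the flasks. Gamma, at 50 °C, and zeta, at 100 °C, lie outside the temperatures of the earlier runs, so their figures are extrapolations. Spring already stands at 56% by 10.0 min, so the time of 15 min can stay. The wells should go to reagent charge, and temperature can be left.

The forecast differs from this flat figure. It named zeta, with zeta 40% (33% to 48%), theta 37% (31% to 44%) and gamma 31% (23% to 38%), and its words were “Hotter should give slightly more”.

The flasks give zeta 41.5%, theta 42.0% and gamma 42.6%, a spread of 1.1 percentage points, inside the margin of 1.5 points, so the verdict is all alike.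

    starting material + reagent → target (k = 330 M⁻¹ s⁻¹, Ea = 40.0 kJ mol⁻¹)
    second substrate + reagent → second product (k = 110 M⁻¹ s⁻¹, Ea = 44.0 kJ mol⁻¹)
    third substrate + reagent → third product (k = 19.0 M⁻¹ s⁻¹, Ea = 47.0 kJ mol⁻¹)
    starting material → decomposition product (k = 5.90 × 10⁻⁵ s⁻¹, Ea = 100 kJ mol⁻¹)
    starting material ⇌ dormant form (K = 1.20, k = 0.120 s⁻¹, Ea = 80.0 kJ mol⁻¹, ΔH = −89.0 kJ mol⁻¹)
    (constants at 50 °C)

In gamma the reagent, the limiting reagent here, stands at 0% at 15.0 min; counted as the spring reading 0.572 was, f in gamma is 0.608, and the remainder of the reagent sits in second product, 0.398 mM, and third product, 0.150 mM. The second-substrate step is one part of the loss: with that step taken away, gamma reaches 57.1%. A neighbour of gamma charged with 8.0 mM of second substrate has f at 0.366, lower than in gamma, and ends with target at 25.6%.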